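**Retrosynthetic overview**

1. Target 29 ⇐ silylated acetate 28 ⇐ (1S)-carbinol 27 ⇐ enone 26 ⇐ carbinol 25. The only ring, the eleven-membered carbocycle C1–C11, is closed at C1–C2 by CrCl2/NiCl2 coupling of the (Z)-C2 iodoalkene with the C1 aldehyde of 24; C1 is then fixed by oxidation and CBS reduction.
2. 24 ⇐ iodo dienol 18 by C4 aroylation (acid 21, from 4-hydroxybenzoic acid 19), C1 desilylation and oxidation.
3. 18 ⇐ alkyne 8 + AlMe3 15 + (S)-epoxide 14. The plan rests on the E-trisubstituted C6=C7 alkene of the ring, with its methyl on C7 and the C4 carbinol one CH2 (C5) away, a homoallylic alcohol unit; C7–CH3 and C5–C6 are made in one flask.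
4. 8 ⇐ methyl isobutyrate 3 + chloride 1 (C11 quaternary carbon by enolate alkylation); 14 ⇐ propargyl alcohol 9 (carbomagnesiation–iodination, oxidation, methylene transfer, hydrolytic kinetic resolution).

Key step: step 10

Assumption: ring atoms are numbered C1 (acetoxy carbon), C2=C3, C4 (aroyloxy carbon), C5, C6=C7, C8–C10, C11 (CMe2); in this numbering the target is (1S,2Z,4R,6E), and the same atom labels are used for the open-chain intermediates.

**Route**

Step 1
Reactants: 1 (5-chloropent-1-yn-1-yl)trimethylsilane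
Product: 2 (5-iodopent-1-yn-1-yl)trimethylsilane
Conditions: NaI (3 equiv), acetone, reflux
Reagents that add atoms: sodium iodide [Na+].[I-]
Why: Finkelstein exchange at a primary carbon, driven by precipitation of NaCl, should give the iodide needed for a clean enolate alkylation.

Step 2
Reactants: 3 methyl isobutyrate; 2 (5-iodopent-1-yn-1-yl)trimethylsilane
Product: 5 methyl 2,2-dimethyl-7-(trimethylsilyl)hept-6-ynoate, via lithium enolate 4 (not isolated)
Conditions: LDA (commercial solution), THF, −78 °C; then 2, DMPU, −78 °C → rt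
Reagents that add atoms: none
Why: SN2 alkylation of a fully substituted ester enolate with a primary iodide should build the C11 quaternary carbon, the C-silyl group keeping the alkyne C–H from quenching the enolate.

Step 3
Reactants: 5 methyl 2,2-dimethyl-7-(trimethylsilyl)hept-6-ynoate
Product: 6 2,2-dimethyl-7-(trimethylsilyl)hept-6-yn-1-ol
Conditions: LiAlH4, Et2O, 0 °C → rt; aq. Rochelle salt
Reagents that add atoms: none
Why: Hydride reduction of the ester to the primary alcohol (future C1) should proceed without touching the unactivated silylalkyne.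

Step 4
Reactants: 6 2,2-dimethyl-7-(trimethylsilyl)hept-6-yn-1-ol
Product: 7 2,2-dimethylhept-6-yn-1-ol
Conditions: K2CO3 (0.2 equiv), MeOH, rt
Reagents that add atoms: none
Why: Methoxide-mediated protodesilylation of an alkynylsilane is routine and should free the terminal alkyne required for carbometalation.

Step 5
Reactants: 7 2,2-dimethylhept-6-yn-1-ol
Product: 8 tert-butyl[(2,2-dimethylhept-6-yn-1-yl)oxy]dimethylsilane
Conditions: TBSCl, imidazole, DMAP (cat.), DMF, rt
Reagents that add atoms: tert-butyldimethylsilyl chloride CC(C)(C)[Si](C)(C)Cl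
Why: Standard silylation of a primary alcohol should give an ether that tolerates AlMe3, Cp2ZrCl2 and the alanate.

Step 6
Reactants: 9 propargyl alcohol
Product: 11 (Z)-3-iodo-2-methylprop-2-en-1-ol, via alkenylmagnesium chelate 10 (not isolated)
Conditions: MeMgBr (2.5 equiv), CuI (10 mol %), THF, −10 °C → rt; then I2, −78 → 0 °C
Reagents that add atoms: methylmagnesium bromide C[Mg]Br; iodine I-I
Why: Copper-catalysed anti-carbomagnesiation of the propargylic alkoxide should place methyl on the internal carbon and magnesium on the terminus cis to CH2O in a five-membered chelate, so that iodinolysis with retention gives the Z iodoalkene (future C2=C3).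

Step 7
Reactants: 11 (Z)-3-iodo-2-methylprop-2-en-1-ol
Product: 12 (Z)-3-iodo-2-methylprop-2-enal
Conditions: activated MnO2, CH2Cl2, rt, dark; used directly
Reagents that add atoms: none
Why: Heterogeneous allylic oxidation with MnO2 under neutral conditions should give the enal with the Z geometry intact, provided it is used at once.

Step 8
Reactants: 12 (Z)-3-iodo-2-methylprop-2-enal
Product: 13 rac-2-[(Z)-1-iodoprop-1-en-2-yl]oxirane
Conditions: Me3S+ I− (1.3 equiv), KHMDS (1.2 equiv), THF, −20 → 0 °C; then 12, −78 → 0 °C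
Reagents that add atoms: trimethylsulfonium iodide C[S+](C)C.[I-]
Why: Corey–Chaykovsky methylene transfer from dimethylsulfonium methylide adds 1,2 to the non-enolisable enal and closes the oxirane (C4–C5), giving the racemate because no chiral element is present.

Step 9
Reactants: 13 rac-2-[(Z)-1-iodoprop-1-en-2-yl]oxirane
Product: 14 (S)-2-[(Z)-1-iodoprop-1-en-2-yl]oxirane
Conditions: (S,S)-(salen)Co(OAc) (1 mol %; salen = N,N′-bis(3,5-di-tert-butylsalicylidene)cyclohexane-1,2-diamine dianion), H2O (0.55 equiv), THF, 0 °C → rt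
Reagents that add atoms: none
Why: Jacobsen hydrolytic kinetic resolution, in which the chiral cobalt salen complex hydrates one enantiomer of a terminal epoxide much faster than the other; by analogy with simple 2-substituted oxiranes the (S,S) catalyst should consume the R epoxide and leave the S enantiomer, which carries the future 4R centre (configuration to be checked before use).

Step 10
Reactants: 8 tert-butyl[(2,2-dimethylhept-6-yn-1-yl)oxy]dimethylsilane; 15 trimethylaluminium; 14 (S)-2-[(Z)-1-iodoprop-1-en-2-yl]oxirane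
Product: 18 (1Z,3R,5E)-11-[(tert-butyldimethylsilyl)oxy]-1-iodo-2,6,10,10-tetramethylundeca-1,5-dien-3-ol, via alkenylalane 16 (not isolated), via lithium alanate 17 (not isolated)
Conditions: 15 (2 equiv), Cp2ZrCl2 (0.25 equiv), ClCH2CH2Cl, 0 °C → rt; volatiles removed in vacuo; n-BuLi (1 equiv per Al), hexane/THF, −40 → 0 °C; then 14 (0.7 equiv), THF, −40 °C → rt; aq. Rochelle salt
Reagents that add atoms: trimethylaluminium (compound 15) C[Al](C)C
Why: Cp2ZrCl2 and AlMe3 form a bimetallic methylzirconocene species that adds CH3 and metal syn across the terminal alkyne with CH3 on the internal carbon (C7), and transfer of the alkenyl group to aluminium gives alane 16; n-BuLi then turns 16 into the tetracoordinate alanate 17, which hands the alkenyl group with retention to the CH2 terminus of epoxide 14 by SN2 attack (C5–C6). The closest known reaction type is the zirconium-catalysed methylalumination of 1-alkynes (Negishi carboalumination) followed by opening of monosubstituted oxiranes with lithium alkenylalanates. No ring is closed. No stereocentre is created: C4 is carried unchanged from 14 because its C–O bond is not broken, and the E geometry of C6=C7 follows from syn addition and retentive transfer. The step needs methyl on C7 and not on C6, which the terminal alkyne secures, and attack at C5 in preference to the allylic C4 or SN2′ attack at C2, which is favoured because the ate complex is not Lewis acidic, C4 is flanked by the fully substituted C3, and C2 carries iodine. The C–I bond should survive because all n-BuLi is bound to aluminium before 14 is added.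

Step 11
Reactants: 19 4-hydroxybenzoic acid
Product: 21 4-[(triisopropylsilyl)oxy]benzoic acid, via bis-silyl ester 20 (not isolated)
Conditions: TIPSCl (2.2 equiv), imidazole, DMF, rt; then K2CO3, THF/H2O, rt; dilute citric acid work-up
Reagents that add atoms: triisopropylsilyl chloride CC(C)[Si](Cl)(C(C)C)C(C)C
Why: Exhaustive silylation followed by selective hydrolysis of the far more labile silyl ester should leave the aryl silyl ether; TIPS is chosen on the phenol so that it outlasts the later acidic removal of the primary TBS ether.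

Step 12
Reactants: 18 (1Z,3R,5E)-11-[(tert-butyldimethylsilyl)oxy]-1-iodo-2,6,10,10-tetramethylundeca-1,5-dien-3-ol; 21 4-[(triisopropylsilyl)oxy]benzoic acid
Product: 22 (1Z,3R,5E)-11-[(tert-butyldimethylsilyl)oxy]-1-iodo-2,6,10,10-tetramethylundeca-1,5-dien-3-yl 4-[(triisopropylsilyl)oxy]benzoate
Conditions: EDC·HCl, DMAP, CH2Cl2, 0 °C → rt
Reagents that add atoms: none
Why: Steglich esterification acylates the C4 oxygen without breaking the C4–O bond, so the 4R configuration is retained.

Step 13
Reactants: 22 (1Z,3R,5E)-11-[(tert-butyldimethylsilyl)oxy]-1-iodo-2,6,10,10-tetramethylundeca-1,5-dien-3-yl 4-[(triisopropylsilyl)oxy]benzoate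
Product: 23 (1Z,3R,5E)-11-hydroxy-1-iodo-2,6,10,10-tetramethylundeca-1,5-dien-3-yl 4-[(triisopropylsilyl)oxy]benzoate
Conditions: CSA (0.1 equiv), MeOH/CH2Cl2 1:1, 0 °C → rt
Reagents that add atoms: none
Why: Acid-catalysed methanolysis cleaves a primary alkyl TBS ether much faster than an electron-poor aryl TIPS ether, so the C1 hydroxyl should be released selectively.

Step 14
Reactants: 23 (1Z,3R,5E)-11-hydroxy-1-iodo-2,6,10,10-tetramethylundeca-1,5-dien-3-yl 4-[(triisopropylsilyl)oxy]benzoate
Product: 24 (1Z,3R,5E)-1-iodo-2,6,10,10-tetramethyl-11-oxoundeca-1,5-dien-3-yl 4-[(triisopropylsilyl)oxy]benzoate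
Conditions: Dess–Martin periodinane, CH2Cl2, 0 °C → rt
Reagents that add atoms: none
Why: Dess–Martin oxidation of the neopentyl primary alcohol should give the non-enolisable C1 aldehyde without affecting the iodoalkene, ester or silyl ether.

Step 15
Reactants: 24 (1Z,3R,5E)-1-iodo-2,6,10,10-tetramethyl-11-oxoundeca-1,5-dien-3-yl 4-[(triisopropylsilyl)oxy]benzoate
Product: 25 (2Z,4R,6E)-1-hydroxy-3,7,11,11-tetramethylcycloundeca-2,6-dien-4-yl 4-[(triisopropylsilyl)oxy]benzoate (both C1 epimers)
Conditions: CrCl2 (8 equiv), NiCl2 (0.1 equiv), degassed DMSO, rt, slow addition of 24 (final 0.003 M)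
Reagents that add atoms: none
Why: Nozaki–Hiyama–Kishi macrocyclisation, in which zerovalent nickel inserts into the C2–I bond, the alkenyl group passes to trivalent chromium with retention of the Z geometry and adds chemoselectively to the aldehyde (esters are left alone), should close the eleven-membered ring at C1–C2 under high dilution; the C1 configuration is not relied on here because it is reset in steps 16 and 17.

Step 16
Reactants: 25 (2Z,4R,6E)-1-hydroxy-3,7,11,11-tetramethylcycloundeca-2,6-dien-4-yl 4-[(triisopropylsilyl)oxy]benzoate (both C1 epimers)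
Product: 26 (2Z,4R,6E)-3,7,11,11-tetramethyl-1-oxocycloundeca-2,6-dien-4-yl 4-[(triisopropylsilyl)oxy]benzoate
Conditions: Dess–Martin periodinane, pyridine, CH2Cl2, 0 °C
Reagents that add atoms: none
Why: Buffered Dess–Martin oxidation should converge both C1 epimers on one enone; C11 has no hydrogen, so the ketone cannot enolise toward the ring, and the neutral conditions should spare the Z alkene and the C4 ester.

Step 17
Reactants: 26 (2Z,4R,6E)-3,7,11,11-tetramethyl-1-oxocycloundeca-2,6-dien-4-yl 4-[(triisopropylsilyl)oxy]benzoate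
Product: 27 (1S,2Z,4R,6E)-1-hydroxy-3,7,11,11-tetramethylcycloundeca-2,6-dien-4-yl 4-[(triisopropylsilyl)oxy]benzoate
Conditions: (R)-2-methyl-CBS-oxazaborolidine (0.5 equiv), catecholborane (2 equiv), toluene, −78 → −40 °C
Reagents that add atoms: none
Why: Corey–Bakshi–Shibata reduction, in which the oxazaborolidine binds the ketone on the lone pair remote from the larger flank (taken to be the quaternary C11 rather than the C2 alkenyl arm) and delivers hydride 1,2 from the nitrogen-bound borane, should set 1S under reagent control with the (R) catalyst; catecholborane at low temperature avoids hydroboration of the alkenes.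

Step 18
Reactants: 27 (1S,2Z,4R,6E)-1-hydroxy-3,7,11,11-tetramethylcycloundeca-2,6-dien-4-yl 4-[(triisopropylsilyl)oxy]benzoate
Product: 28 (1S,2Z,4R,6E)-1-acetoxy-3,7,11,11-tetramethylcycloundeca-2,6-dien-4-yl 4-[(triisopropylsilyl)oxy]benzoate
Conditions: Ac2O, DMAP, Et3N, CH2Cl2, rt
Reagents that add atoms: acetic anhydride CC(=O)OC(C)=O
Why: DMAP-catalysed acetylation acylates the hindered C1 oxygen without breaking the C1–O bond, so 1S is retained.

Step 19
Reactants: 28 (1S,2Z,4R,6E)-1-acetoxy-3,7,11,11-tetramethylcycloundeca-2,6-dien-4-yl 4-[(triisopropylsilyl)oxy]benzoate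
Product: 29 (1S,2Z,4R,6E)-1-acetoxy-3,7,11,11-tetramethylcycloundeca-2,6-dien-4-yl 4-hydroxybenzoate (CNP0246761.2)
Conditions: TBAF, AcOH (1:1), THF, 0 °C
Reagents that add atoms: none
Why: Fluoride cleaves the electron-poor aryl silyl ether within minutes, and the acetic acid buffer should keep the phenoxide from attacking the allylic acetate or the benzoate.

**Compound list**

1 | (5-chloropent-1-yn-1-yl)trimethylsilane | C[Si](C)(C)C#CCCCCl | starting material
2 | (5-iodopent-1-yn-1-yl)trimethylsilane | C[Si](C)(C)C#CCCCI | intermediate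
3 | methyl isobutyrate | COC(=O)C(C)C | starting material
4 | lithium enolate of methyl isobutyrate (lithium 1-methoxy-2-methylprop-1-en-1-olate) | COC(O[Li])=C(C)C | intermediate (not isolated)
5 | methyl 2,2-dimethyl-7-(trimethylsilyl)hept-6-ynoate | COC(=O)C(C)(C)CCCC#C[Si](C)(C)C | intermediate
6 | 2,2-dimethyl-7-(trimethylsilyl)hept-6-yn-1-ol | OCC(C)(C)CCCC#C[Si](C)(C)C | intermediate
7 | 2,2-dimethylhept-6-yn-1-ol | OCC(C)(C)CCCC#C | intermediate
8 | tert-butyl[(2,2-dimethylhept-6-yn-1-yl)oxy]dimethylsilane | C#CCCCC(C)(C)CO[Si](C)(C)C(C)(C)C | intermediate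
9 | propargyl alcohol | C#CCO | starting material
10 | 4-methyl-2,5-dihydro-1,2-oxamagnesole (cyclic alkenylmagnesium alkoxide, Mg cis to CH2O) | CC1=C[Mg]OC1 | intermediate (not isolated)
11 | (Z)-3-iodo-2-methylprop-2-en-1-ol | I/C=C(/C)CO | intermediate
12 | (Z)-3-iodo-2-methylprop-2-enal | I/C=C(/C)C=O | intermediate
13 | rac-2-[(Z)-1-iodoprop-1-en-2-yl]oxirane | I/C=C(/C)C1CO1 | intermediate
14 | (S)-2-[(Z)-1-iodoprop-1-en-2-yl]oxirane | I/C=C(/C)[C@H]1CO1 | intermediate
15 | trimethylaluminium | C[Al](C)C | starting material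
16 | (E)-{7-[(tert-butyldimethylsilyl)oxy]-2,6,6-trimethylhept-1-en-1-yl}dimethylalane | C[Al](C)/C=C(\C)CCCC(C)(C)CO[Si](C)(C)C(C)(C)C | intermediate (not isolated)
17 | lithium butyl{(E)-7-[(tert-butyldimethylsilyl)oxy]-2,6,6-trimethylhept-1-en-1-yl}dimethylaluminate | [Li+].CCCC[Al-](C)(C)/C=C(\C)CCCC(C)(C)CO[Si](C)(C)C(C)(C)C | intermediate (not isolated)
18 | (1Z,3R,5E)-11-[(tert-butyldimethylsilyl)oxy]-1-iodo-2,6,10,10-tetramethylundeca-1,5-dien-3-ol | I/C=C(/C)[C@H](O)C/C=C(\C)CCCC(C)(C)CO[Si](C)(C)C(C)(C)C | intermediate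
19 | 4-hydroxybenzoic acid | OC(=O)c1ccc(O)cc1 | starting material
20 | triisopropylsilyl 4-[(triisopropylsilyl)oxy]benzoate | CC(C)[Si](OC(=O)c1ccc(O[Si](C(C)C)(C(C)C)C(C)C)cc1)(C(C)C)C(C)C | intermediate (not isolated)
21 | 4-[(triisopropylsilyl)oxy]benzoic acid | OC(=O)c1ccc(O[Si](C(C)C)(C(C)C)C(C)C)cc1 | intermediate
22 | (1Z,3R,5E)-11-[(tert-butyldimethylsilyl)oxy]-1-iodo-2,6,10,10-tetramethylundeca-1,5-dien-3-yl 4-[(triisopropylsilyl)oxy]benzoate | I/C=C(/C)[C@H](OC(=O)c1ccc(O[Si](C(C)C)(C(C)C)C(C)C)cc1)C/C=C(\C)CCCC(C)(C)CO[Si](C)(C)C(C)(C)C | intermediate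
23 | (1Z,3R,5E)-11-hydroxy-1-iodo-2,6,10,10-tetramethylundeca-1,5-dien-3-yl 4-[(triisopropylsilyl)oxy]benzoate | I/C=C(/C)[C@H](OC(=O)c1ccc(O[Si](C(C)C)(C(C)C)C(C)C)cc1)C/C=C(\C)CCCC(C)(C)CO | intermediate
24 | (1Z,3R,5E)-1-iodo-2,6,10,10-tetramethyl-11-oxoundeca-1,5-dien-3-yl 4-[(triisopropylsilyl)oxy]benzoate | I/C=C(/C)[C@H](OC(=O)c1ccc(O[Si](C(C)C)(C(C)C)C(C)C)cc1)C/C=C(\C)CCCC(C)(C)C=O | intermediate
25 | (2Z,4R,6E)-1-hydroxy-3,7,11,11-tetramethylcycloundeca-2,6-dien-4-yl 4-[(triisopropylsilyl)oxy]benzoate, both C1 epimers | OC1/C=C(/C)[C@H](OC(=O)c2ccc(O[Si](C(C)C)(C(C)C)C(C)C)cc2)C/C=C(\C)CCCC1(C)C | intermediate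
26 | (2Z,4R,6E)-3,7,11,11-tetramethyl-1-oxocycloundeca-2,6-dien-4-yl 4-[(triisopropylsilyl)oxy]benzoate | O=C1/C=C(/C)[C@H](OC(=O)c2ccc(O[Si](C(C)C)(C(C)C)C(C)C)cc2)C/C=C(\C)CCCC1(C)C | intermediate
27 | (1S,2Z,4R,6E)-1-hydroxy-3,7,11,11-tetramethylcycloundeca-2,6-dien-4-yl 4-[(triisopropylsilyl)oxy]benzoate | O[C@H]1/C=C(/C)[C@H](OC(=O)c2ccc(O[Si](C(C)C)(C(C)C)C(C)C)cc2)C/C=C(\C)CCCC1(C)C | intermediate
28 | (1S,2Z,4R,6E)-1-acetoxy-3,7,11,11-tetramethylcycloundeca-2,6-dien-4-yl 4-[(triisopropylsilyl)oxy]benzoate | CC(=O)O[C@H]1/C=C(/C)[C@H](OC(=O)c2ccc(O[Si](C(C)C)(C(C)C)C(C)C)cc2)C/C=C(\C)CCCC1(C)C | intermediate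
29 | (1S,2Z,4R,6E)-1-acetoxy-3,7,11,11-tetramethylcycloundeca-2,6-dien-4-yl 4-hydroxybenzoate | CC(=O)O[C@H]1/C=C(/C)[C@H](OC(=O)c2ccc(O)cc2)C/C=C(\C)CCCC1(C)C | target

**Step count**

Total: 19 steps. Longest linear sequence: 14 steps (steps 1–5, 10, 12–19).

**Steps most likely to fail**

Step 10 (alanate opening of the alkenyl oxirane). The alanate may react sluggishly with the substituted oxirane, may attack at the allylic carbon or in an SN2′ sense, or may erode the C–I bond. The fallback sets out from alanate 17 and returns at 18, moving the C4 centre to a ketone reduction and building the iodoalkene last.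
- Alanate 17 is treated with ethylene oxide, the best-precedented electrophile for such ate complexes, to give (E)-9-[(tert-butyldimethylsilyl)oxy]-4,8,8-trimethylnon-3-en-1-ol F1.
- Dess–Martin oxidation gives (E)-9-[(tert-butyldimethylsilyl)oxy]-4,8,8-trimethylnon-3-enal F2, used at once.
- Lithium (trimethylsilyl)acetylide in THF at −78 °C gives rac-(E)-11-[(tert-butyldimethylsilyl)oxy]-6,10,10-trimethyl-1-(trimethylsilyl)undec-5-en-1-yn-3-ol F3.
- Dess–Martin oxidation gives (E)-11-[(tert-butyldimethylsilyl)oxy]-6,10,10-trimethyl-1-(trimethylsilyl)undec-5-en-1-yn-3-one F4.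
- Noyori transfer hydrogenation with RuCl[(R,R)-TsDPEN](p-cymene) in i-PrOH should give (R,E)-11-[(tert-butyldimethylsilyl)oxy]-6,10,10-trimethyl-1-(trimethylsilyl)undec-5-en-1-yn-3-ol F5, the catalyst antipode being chosen by analogy with simple alkynyl ketones.
- K2CO3 in MeOH removes the C-silyl group to give (R,E)-11-[(tert-butyldimethylsilyl)oxy]-6,10,10-trimethylundec-5-en-1-yn-3-ol F6.
- The copper-catalysed MeMgBr addition and iodination of step 6, applied to this secondary propargylic alcohol, should put methyl on C3 and iodine on C2 cis to C4, which is compound 18.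

Step 15 (chromium-mediated macrocyclisation). Ring strain in the eleven-membered transition state may let intermolecular coupling, reduction of the C–I bond or Z/E scrambling outrun ring closure. The fallback sets out from aldehyde 24 and returns at enone 26, closing the same C1–C2 bond by an acylative Stille coupling.
- Pinnick oxidation (NaClO2, NaH2PO4, 2-methylbut-2-ene) gives (6E,9R,10Z)-11-iodo-2,2,6,10-tetramethyl-9-({4-[(triisopropylsilyl)oxy]benzoyl}oxy)undeca-6,10-dienoic acid F7.
- Hexamethylditin with Pd(PPh3)4 gives (6E,9R,10Z)-2,2,6,10-tetramethyl-9-({4-[(triisopropylsilyl)oxy]benzoyl}oxy)-11-(trimethylstannyl)undeca-6,10-dienoic acid F8.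
- 1-Chloro-N,N,2-trimethylprop-1-en-1-amine under neutral conditions gives (6E,9R,10Z)-2,2,6,10-tetramethyl-9-({4-[(triisopropylsilyl)oxy]benzoyl}oxy)-11-(trimethylstannyl)undeca-6,10-dienoyl chloride F9.
- Slow addition of F9 to Pd2(dba)3/AsPh3 in toluene under CO (1 atm) should couple the acyl chloride with the alkenylstannane with retention of geometry and give 26 directly.

Step 17 (reagent-controlled reduction). The ring may impose its own facial bias, or the alkenyl arm may act as the larger flank, so that selectivity is poor or reversed. The fallback sets out from the epimer mixture 25 and returns at 27, replacing reagent control by separation and recycling.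
- The C1 epimers of 25 are separated by chromatography and the 1S epimer is taken on as 27.
- The other epimer, (1R,2Z,4R,6E)-1-hydroxy-3,7,11,11-tetramethylcycloundeca-2,6-dien-4-yl 4-[(triisopropylsilyl)oxy]benzoate F10, is oxidised to 26 as in step 16.
- Luche reduction (NaBH4, CeCl3, MeOH, −78 °C) returns 26 to the mixture 25 for another separation.

**Further compounds**

F1 | step 10 | (E)-9-[(tert-butyldimethylsilyl)oxy]-4,8,8-trimethylnon-3-en-1-ol | OCC/C=C(\C)CCCC(C)(C)CO[Si](C)(C)C(C)(C)C
F2 | step 10 | (E)-9-[(tert-butyldimethylsilyl)oxy]-4,8,8-trimethylnon-3-enal | O=CC/C=C(\C)CCCC(C)(C)CO[Si](C)(C)C(C)(C)C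
F3 | step 10 | rac-(E)-11-[(tert-butyldimethylsilyl)oxy]-6,10,10-trimethyl-1-(trimethylsilyl)undec-5-en-1-yn-3-ol | C[Si](C)(C)C#CC(O)C/C=C(\C)CCCC(C)(C)CO[Si](C)(C)C(C)(C)C
F4 | step 10 | (E)-11-[(tert-butyldimethylsilyl)oxy]-6,10,10-trimethyl-1-(trimethylsilyl)undec-5-en-1-yn-3-one | C[Si](C)(C)C#CC(=O)C/C=C(\C)CCCC(C)(C)CO[Si](C)(C)C(C)(C)C
F5 | step 10 | (R,E)-11-[(tert-butyldimethylsilyl)oxy]-6,10,10-trimethyl-1-(trimethylsilyl)undec-5-en-1-yn-3-ol | C[Si](C)(C)C#C[C@H](O)C/C=C(\C)CCCC(C)(C)CO[Si](C)(C)C(C)(C)C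
F6 | step 10 | (R,E)-11-[(tert-butyldimethylsilyl)oxy]-6,10,10-trimethylundec-5-en-1-yn-3-ol | C#C[C@H](O)C/C=C(\C)CCCC(C)(C)CO[Si](C)(C)C(C)(C)C
F7 | step 15 | (6E,9R,10Z)-11-iodo-2,2,6,10-tetramethyl-9-({4-[(triisopropylsilyl)oxy]benzoyl}oxy)undeca-6,10-dienoic acid | I/C=C(/C)[C@H](OC(=O)c1ccc(O[Si](C(C)C)(C(C)C)C(C)C)cc1)C/C=C(\C)CCCC(C)(C)C(=O)O
F8 | step 15 | (6E,9R,10Z)-2,2,6,10-tetramethyl-9-({4-[(triisopropylsilyl)oxy]benzoyl}oxy)-11-(trimethylstannyl)undeca-6,10-dienoic acid | C[Sn](C)(C)/C=C(/C)[C@H](OC(=O)c1ccc(O[Si](C(C)C)(C(C)C)C(C)C)cc1)C/C=C(\C)CCCC(C)(C)C(=O)O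
F9 | step 15 | (6E,9R,10Z)-2,2,6,10-tetramethyl-9-({4-[(triisopropylsilyl)oxy]benzoyl}oxy)-11-(trimethylstannyl)undeca-6,10-dienoyl chloride | C[Sn](C)(C)/C=C(/C)[C@H](OC(=O)c1ccc(O[Si](C(C)C)(C(C)C)C(C)C)cc1)C/C=C(\C)CCCC(C)(C)C(Cl)=O
F10 | step 17 | (1R,2Z,4R,6E)-1-hydroxy-3,7,11,11-tetramethylcycloundeca-2,6-dien-4-yl 4-[(triisopropylsilyl)oxy]benzoate | O[C@@H]1/C=C(/C)[C@H](OC(=O)c2ccc(O[Si](C(C)C)(C(C)C)C(C)C)cc2)C/C=C(\C)CCCC1(C)C
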